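The dusk run held 2.24 times the Z of the noon run, yet the ratio of their Q readings at 15.0 min is 1.01. In percent of the charge, Q does not follow the charge. Two chemists read these curves differently.

| setting | noon | dusk | flask |
|---|---|---|---|
| Z | 0.17 M | 0.38 M | 0.25 M |
| X | 17 mM (held) | 17 mM (held) | 17 mM (held) |
| remark | run made earlier | run made earlier |  |
| time |  |  | 50 min |

| run | time / min | Q / % |
|---|---|---|
| noon | 6.00 | 29.7 |
| noon | 12.0 | 44.0 |
| noon | 15.0 | 47.6 |
| noon | 25.0 | 55.6 |
| noon | 30.0 | 56.3 |
| noon | 40.0 | 57.6 |
| dusk | 2.00 | 11.9 |
| dusk | 6.00 | 27.8 |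
| dusk | 12.0 | 43.1 |
| dusk | 15.0 | 48.2 |
| dusk | 25.0 | 54.3 |
| dusk | 30.0 | 56.2 |
| dusk | 40.0 | 58.1 |

(scatter of a reading: 0.5 percentage points)

* Q at 50 min, in percent of the Z charged
* the change that raises the amount of Q at 50 min, in percent of the Z charged most ("none" if none brings more than 2 percentage points) (blue / ochre / none)
* amount of Q at 50 min, in percent of the Z charged, after blue

- blue: doubling the transfer coefficient of X, all else as stated
- ochre: doubling the saturation concentration of X, all else as stated

- at the start none of L is dissolved
- steps under discussion: X <-> L; Z + L -> Q; Z -> G; 2 L -> E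

The first reads a clock. The dusk run gained 1.9 percentage points from 30.0 min to 40.0 min. The same step again gives 60.0 % at 50 min.

The second counts turnovers. If c(L) stays steady, Z decays pseudo-first-order. Let S, the plateau of Q, be taken as the dusk reading at 40.0 min. The dusk reading Q at 15.0 min then gives ln(S/(S−Q)) divided by that time. This is the turnover rate, the e-foldings of Z per minute: 0.118 min⁻¹. It is a reading and carries the scatter.

At 40.0 min the dusk run has had 4.72 turnovers, so about 0.892 % of its Z remains. That is less than the clock's gain, so the clock asks for more than the Z can give.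

I side with the count. The flask gets 5.90 turnovers, leaving 0.274 % of its Z. My Q is S(1−e^(−N)), or 57.9 %.

The forecast, from its own fit, says 58.3 %, with 58.8 % after blue and ochre as best: “Z is essentially gone”. I also expect ochre to beat blue.

The simulation gives 57.9 %, with 0.27 % of the Z left. Blue gives 58.8 %, a gain of 0.9 points. Ochre gains 15 points, so ochre is best. The clock has its region early: at 20.7 min this flask's Q stands 5 points from its answer.

    X ⇌ L, rate k1*(csat - [L]) (kL = 17.0 min⁻¹)
    Z + L → Q (k = 4.30 M⁻¹ min⁻¹)
    Z → G (k = 0.0490 min⁻¹)
    2 L → E (k = 22.0 M⁻¹ min⁻¹)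

The neighbouring flask is the same charge read at 12 min. It gets 1.42 turnovers, which leaves 24.3 % of the Z and gives Q of 44.0 %. The simulation has Z at 25 % and Q at 43.6 %.

All runs stem from a simulated flask from invented constants; noise was put on by code.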